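**Strategy**

The hexamer is a chain of six rings joined by CH2 bridges: ring A (butyrylfilicinic acid), rings B–E (butyrylphloroglucinols) and ring F (C-methyl butyrylphloroglucinol). The route rests on cutting the bond between the bridging CH2 on ring D and the ring-E carbon. That CH2 sits ortho to two phenolic OH groups of ring D, so a ring-D Mannich base (CH2NMe2) of the A–B–C–D tetramer expels dimethylamine to an o-quinone methide, which is captured by the single unsubstituted, OH-flanked carbon of ring E in the E–F dimer. One operation thus unites tetramer and dimer, unprotected; every fragment is built by the same Mannich/o-quinone methide logic.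

Key step: step 9

Remark: all compounds are written in the enol/keto tautomer used for the target. The target has no stereocentre, so no step has to control configuration. Mannich bases are expected to exist as internal ammonium phenolates/enolates and are written as neutral amines.

**Route**

Step 1
Reactants: 1 phloroglucinol; 2 butyryl chloride
Product: 3 butyrylphloroglucinol [1-(2,4,6-trihydroxyphenyl)butan-1-one]
Conditions: AlCl3 (4 equiv), PhNO2/CH2Cl2, 0 °C to 45 °C; ice/aq. HCl
Reagents that add atoms: butyryl chloride, CCCC(=O)Cl
Why: Friedel–Crafts C-acylation of the strongly activated triol; the first acyl group deactivates the ring, so mono-acylation should dominate.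

Step 2
Reactants: 3 butyrylphloroglucinol; 4 iodomethane
Product: 5 butyrylfilicinic acid (2-butanoyl-3,5-dihydroxy-4,4-dimethylcyclohexa-2,5-dien-1-one)
Conditions: NaOMe (3.5 equiv), MeI (2.2 equiv), MeOH, 0 °C to rt; aq. HCl; chromatography
Reagents that add atoms: iodomethane, CI
Why: Double C-methylation of the phloroglucinolate at one ring carbon dearomatises the ring to the gem-dimethyl β-triketone, whose vinylogous-acid anion resists further alkylation; this is the established preparation of acylfilicinic acids, with mono- and trimethyl congeners to be separated.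

Step 3
Reactants: 5 butyrylfilicinic acid; 6 bis(dimethylamino)methane; 3 butyrylphloroglucinol (6 equiv)
Product: 8 dimer A–B (ring A bridged by CH2 from C-6 to C-3 of ring B; C-5 of ring B unsubstituted), via triketone Mannich base 7 (not isolated)
Conditions: Me2NCH2NMe2 (1.0 equiv), THF, −10 °C (5 added slowly to the aminal); then 3 (6 equiv), 45 °C; dilute HCl work-up
Reagents that add atoms: bis(dimethylamino)methane, CN(C)CN(C)C
Why: Mannich reaction at the only C–H ring carbon of 5, then loss of dimethylamine from zwitterion 7 to the 6-methylene triketone and Michael (Friedel–Crafts type) capture by 3, whose excess should suppress double alkylation.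

Step 4
Reactants: 3 butyrylphloroglucinol (4 equiv); 9 formaldehyde
Product: 10 methylenebis(butyrylphloroglucinol) (symmetrical dimer, the future rings C and D; one free ring C–H on each ring)
Conditions: 37% aq. CH2O (1 equiv), KOH (0.2 equiv, catalytic), MeOH/H2O, 0 °C to rt; AcOH quench
Reagents that add atoms: formaldehyde, C=O
Why: Base-catalysed phenol–formaldehyde condensation (hydroxymethylation, o-quinone methide, Michael addition); the excess of 3 should stop the chain at the dimer.

Step 5
Reactants: 8 dimer A–B; 6 bis(dimethylamino)methane; 10 methylenebis(butyrylphloroglucinol) (4 equiv)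
Product: 12 tetramer A–B–C–D (ring D keeps one unsubstituted ring carbon), via ring-B Mannich base 11 (not isolated)
Conditions: Me2NCH2NMe2 (1.0 equiv), THF, 0 °C to rt; then 10 (4 equiv), 50 °C; dilute HCl work-up; Sephadex LH-20
Reagents that add atoms: bis(dimethylamino)methane, CN(C)CN(C)C
Why: Mannich reaction at the single free carbon of ring B, thermal loss of dimethylamine to the ring-B o-quinone methide and conjugate addition of one of the two equivalent free carbons of 10, used in excess so that only one terminus should react.

Step 6
Reactants: 12 tetramer A–B–C–D; 6 bis(dimethylamino)methane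
Product: 13 tetramer Mannich base (CH2NMe2 on C-5 of ring D)
Conditions: Me2NCH2NMe2 (1.5 equiv), THF, 0 °C to rt; evaporation, trituration with Et2O
Reagents that add atoms: bis(dimethylamino)methane, CN(C)CN(C)C
Why: Mannich aminomethylation at the only unsubstituted ring carbon of 12; the product should separate as an internal ammonium enolate and the volatile excess aminal is removed in vacuo.

Step 7
Reactants: 14 2-methylphloroglucinol; 2 butyryl chloride
Product: 15 1-(2,4,6-trihydroxy-3-methylphenyl)butan-1-one (ring F)
Conditions: AlCl3 (4 equiv), PhNO2/CH2Cl2, 0 °C to 45 °C; ice/aq. HCl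
Reagents that add atoms: butyryl chloride, CCCC(=O)Cl
Why: Friedel–Crafts acylation; the two free positions of 14 are equivalent, so a single regioisomer is expected.

Step 8
Reactants: 15 ring F ketone; 6 bis(dimethylamino)methane; 3 butyrylphloroglucinol (6 equiv)
Product: 17 dimer E–F (ring E keeps one unsubstituted ring carbon), via ring-F Mannich base 16 (not isolated)
Conditions: Me2NCH2NMe2 (1.0 equiv), THF, 0 °C to rt; then 3 (6 equiv), 50 °C; dilute HCl work-up
Reagents that add atoms: bis(dimethylamino)methane, CN(C)CN(C)C
Why: Mannich reaction at the only free carbon of 15, o-quinone methide formation and capture by excess 3, as in step 3.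

Step 9
Reactants: 13 tetramer Mannich base; 17 dimer E–F (1.2 equiv)
Product: 18 target hexamer A–B–C–D–E–F
Conditions: 1,4-dioxane, AcOH/NaOAc buffer, 50 °C, argon, slow addition of 13 to 17; dilute HCl work-up; Sephadex LH-20
Reagents that add atoms: none
Why: The ring-D phenol of 13 is hydrogen-bonded to (or has protonated) the benzylic dimethylamino group, so mild heating should cause E1cB-type loss of dimethylamine and unmask an o-quinone methide across C-5 of ring D and its exocyclic CH2. The ring-E carbon of 17 that lies between two OH groups and carries only hydrogen adds to that CH2 in a conjugate (Michael/Friedel–Crafts type) addition, and tautomerisation restores both aromatic rings, which should make the C–C bond formation effectively irreversible under the buffered conditions. The closest known reaction type is the Mannich-base (gramine-type) alkylation of phloroglucinols through o-quinone methides, the usual way to methylene-bridged acylphloroglucinol dimers. No ring is closed and no stereocentre is formed. The step needs C- over O-alkylation at a single site on each partner: O-adducts revert to the quinone methide, 13 has no unsubstituted ring carbon left and 17 has exactly one. It also needs the existing CH2 bridges to stay in place, which the moderate temperature, the acetate buffer that takes up the liberated amine and the slow addition of 13 to an excess of 17 are meant to secure.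

**Compound list**

1 | phloroglucinol (benzene-1,3,5-triol) | Oc1cc(O)cc(O)c1 | starting material
2 | butyryl chloride | CCCC(=O)Cl | starting material
3 | butyrylphloroglucinol, 1-(2,4,6-trihydroxyphenyl)butan-1-one | CCCC(=O)c1c(O)cc(O)cc1O | intermediate
4 | iodomethane | CI | starting material
5 | butyrylfilicinic acid, 2-butanoyl-3,5-dihydroxy-4,4-dimethylcyclohexa-2,5-dien-1-one | CCCC(=O)C1=C(O)C(C)(C)C(O)=CC1=O | intermediate
6 | bis(dimethylamino)methane | CN(C)CN(C)C | starting material
7 | Mannich base of 5, 6-[(dimethylamino)methyl] derivative | CCCC(=O)C1=C(O)C(C)(C)C(O)=C(CN(C)C)C1=O | intermediate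
8 | dimer A–B, butyrylfilicinic acid joined through CH2 to C-3 of butyrylphloroglucinol | CCCC(=O)C1=C(O)C(C)(C)C(O)=C(Cc2c(O)cc(O)c(C(=O)CCC)c2O)C1=O | intermediate
9 | formaldehyde (37% aqueous) | C=O | starting material
10 | methylenebis(butyrylphloroglucinol), two butyrylphloroglucinols joined C-3 to C-3' by CH2 | CCCC(=O)c1c(O)cc(O)c(Cc2c(O)cc(O)c(C(=O)CCC)c2O)c1O | intermediate
11 | ring-B Mannich base of 8 (CH2NMe2 on C-5 of ring B) | CCCC(=O)C1=C(O)C(C)(C)C(O)=C(Cc2c(O)c(CN(C)C)c(O)c(C(=O)CCC)c2O)C1=O | intermediate
12 | tetramer A–B–C–D, ring D with one free ring C–H | CCCC(=O)C1=C(O)C(C)(C)C(O)=C(Cc2c(O)c(Cc3c(O)c(Cc4c(O)cc(O)c(C(=O)CCC)c4O)c(O)c(C(=O)CCC)c3O)c(O)c(C(=O)CCC)c2O)C1=O | intermediate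
13 | tetramer Mannich base, CH2NMe2 on C-5 of ring D | CCCC(=O)C1=C(O)C(C)(C)C(O)=C(Cc2c(O)c(Cc3c(O)c(Cc4c(O)c(CN(C)C)c(O)c(C(=O)CCC)c4O)c(O)c(C(=O)CCC)c3O)c(O)c(C(=O)CCC)c2O)C1=O | intermediate
14 | 2-methylphloroglucinol (2-methylbenzene-1,3,5-triol) | Cc1c(O)cc(O)cc1O | starting material
15 | 1-(2,4,6-trihydroxy-3-methylphenyl)butan-1-one (ring F) | CCCC(=O)c1c(O)cc(O)c(C)c1O | intermediate
16 | Mannich base of 15 (CH2NMe2 on C-5) | CCCC(=O)c1c(O)c(CN(C)C)c(O)c(C)c1O | intermediate
17 | dimer E–F, butyrylphloroglucinol joined through CH2 to C-5 of ring F | CCCC(=O)c1c(O)cc(O)c(Cc2c(O)c(C)c(O)c(C(=O)CCC)c2O)c1O | intermediate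
18 | target hexamer A–B–C–D–E–F | CCCC(=O)C1=C(O)C(C)(C)C(O)=C(Cc2c(O)c(Cc3c(O)c(Cc4c(O)c(Cc5c(O)c(Cc6c(O)c(C)c(O)c(C(=O)CCC)c6O)c(O)c(C(=O)CCC)c5O)c(O)c(C(=O)CCC)c4O)c(O)c(C(=O)CCC)c3O)c(O)c(C(=O)CCC)c2O)C1=O | target

**Summary**

Total step count: 9. Longest linear sequence: 6 steps (steps 1, 2, 3, 5, 6, 9).

Steps most likely to fail:

1. Step 9 (key step). Thermal quinone methide generation in a medium that contains amine could be accompanied by retro-Michael opening and re-closure of the existing CH2 bridges (redistribution of rings along the chain) and by self-condensation of the quinone methide. Fallback, from 12 back to 18: 12 would be condensed with aqueous formaldehyde 9 and p-toluenesulfinic acid (THF/H2O, rt) to the ring-D p-tolylsulfonylmethyl tetramer F1, a base-triggered quinone methide precursor. F1 and 17 with NaHCO3 in THF/H2O at 0 °C should then give 18 by loss of sulfinate and the same conjugate addition, at a temperature below that at which bridges exchange.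

2. Step 5. The symmetrical dimer 10 may be alkylated at both termini, and the product may be hard to separate from the excess of 10. Fallback, from 8 back to 12: 8 would be converted to 11 as before and captured with a tenfold excess of the monomer 3, which is easier to use in large excess and to remove, to give the trimer A–B–C F2. F2 with aminal 6 should give its ring-C Mannich base F3, which on warming with excess 3 should give 12.

3. Step 3. The Mannich base of the β-triketone may lose dimethylamine prematurely, and the enone may then be captured by unreacted 5 (self-condensation) instead of by 3. Fallback, from 5 back to 8: 5 would be condensed on purpose with formaldehyde 9 (0.5 equiv, catalytic KOH, aqueous MeOH) to methylenebis(butyrylfilicinic acid) F4, which should form cleanly because 5 has a single nucleophilic carbon. F4 would then be stirred with excess 3 in dilute aqueous Na2CO3 at rt; base-induced retro-Michael fragmentation (rottlerone-type exchange) should release one molecule of 5 and the methylene triketone, which the phloroglucinolate of 3 captures to give 8.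

**Further compounds**

F1 | step 9 | tetramer A–B–C–D with a p-tolylsulfonylmethyl group on C-5 of ring D | CCCC(=O)C1=C(O)C(C)(C)C(O)=C(Cc2c(O)c(Cc3c(O)c(Cc4c(O)c(CS(=O)(=O)c5ccc(C)cc5)c(O)c(C(=O)CCC)c4O)c(O)c(C(=O)CCC)c3O)c(O)c(C(=O)CCC)c2O)C1=O
F2 | step 5 | trimer A–B–C, ring C with one free ring C–H | CCCC(=O)C1=C(O)C(C)(C)C(O)=C(Cc2c(O)c(Cc3c(O)cc(O)c(C(=O)CCC)c3O)c(O)c(C(=O)CCC)c2O)C1=O
F3 | step 5 | ring-C Mannich base of trimer A–B–C | CCCC(=O)C1=C(O)C(C)(C)C(O)=C(Cc2c(O)c(Cc3c(O)c(CN(C)C)c(O)c(C(=O)CCC)c3O)c(O)c(C(=O)CCC)c2O)C1=O
F4 | step 3 | methylenebis(butyrylfilicinic acid) | CCCC(=O)C1=C(O)C(C)(C)C(O)=C(CC2=C(O)C(C)(C)C(O)=C(C(=O)CCC)C2=O)C1=O
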